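**Retrosynthetic overview**
- The strategy rests on the cyclohexane ring C5–C6–C7–C8–C9–C10: C5, C6, C9 and C10 carry four of its six stereocentres, and the C7–C8 cis-diol lies where the double bond of a [4+2] adduct falls, so that bond is carried as a C7 silyl enol ether.
- Key disconnection: C5–C6 and C9–C10, by a catalytic enantioselective Diels–Alder reaction of a 1,4-dialkoxy-2-silyloxybutadiene with methyl (E)-3-methyl-4-oxobut-2-enoate; the carbocycle is formed first.
- After the cycloaddition: CHO to vinyl, CO2Me to isopropenyl, Rubottom oxidation for C8–O, then the lactone ring is closed second by forming C7–C11 through an intramolecular Reformatsky reaction from a C6 bromoacetate, which fixes C7.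
- End game: C11 methylenation, release of O9, angeloylation, release of O8.
- The two ring ethers are differentiated from the start: 4-methoxybenzyl (PMB) on O6 and naphthalen-2-ylmethyl (NAP) on O9.

Key step: step 7

Remark: ring carbons carry elemanolide numbers, α/β refer to the usual drawing in which the C10 methyl is β, and the facial sense of the cycloaddition is assigned from the accepted formyl-binding model of these boron catalysts with 2-substituted enals, so the (S)-catalyst is assumed to give the enantiomer drawn.

**Route**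

Step 1
Reactants: 1 2-chloro-N-methoxy-N-methylacetamide; 2 4-methoxybenzyl alcohol
Product: 3 N-methoxy-2-[(4-methoxybenzyl)oxy]-N-methylacetamide
Conditions: NaH, THF, 0 °C → rt
Reagents that add atoms: none
Why: Williamson ether synthesis; the sodium alkoxide of 2 displaces the activated α-chloride of 1 (SN2) while the N-methoxy-N-methylamide resists alkoxide attack.

Step 2
Reactants: 3 N-methoxy-2-[(4-methoxybenzyl)oxy]-N-methylacetamide
Product: 4 1-[(4-methoxybenzyl)oxy]but-3-yn-2-one
Conditions: HC≡CMgBr, THF, −78 → 0 °C; inverse quench into cold aq. NaHSO4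
Reagents that add atoms: ethynylmagnesium bromide C#C[Mg]Br
Why: Acylation of an alkynyl Grignard reagent by an N-methoxy-N-methylamide stops at the ketone because the chelated tetrahedral adduct survives until the acidic quench, which also keeps the released amine from adding to the ynone.

Step 3
Reactants: 4 1-[(4-methoxybenzyl)oxy]but-3-yn-2-one; 5 naphthalen-2-ylmethanol
Product: 6 (E)-1-[(4-methoxybenzyl)oxy]-4-(naphthalen-2-ylmethoxy)but-3-en-2-one
Conditions: 1,4-diazabicyclo[2.2.2]octane (10 mol %), CH2Cl2, 0 °C → rt
Reagents that add atoms: none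
Why: Amine-catalysed oxa-Michael addition of an alcohol to a terminal ynone should give the β-alkoxy enone as its thermodynamically preferred E isomer.

Step 4
Reactants: 6 (E)-1-[(4-methoxybenzyl)oxy]-4-(naphthalen-2-ylmethoxy)but-3-en-2-one
Product: 7 (1Z,3E)-1-[(4-methoxybenzyl)oxy]-4-(naphthalen-2-ylmethoxy)-2-(tert-butyldimethylsilyloxy)buta-1,3-diene
Conditions: tBuMe2SiOSO2CF3, Et3N, Et2O, −78 → 0 °C; used after filtration through Et3N-deactivated silica
Reagents that add atoms: tert-butyldimethylsilyl trifluoromethanesulfonate CC(C)(C)[Si](C)(C)OS(=O)(=O)C(F)(F)F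
Why: Soft enolisation of the only enolisable position, the CH2(OPMB) group, gives the silyl dienol ether; the Z enol ether (OPMB cis to OSi) avoids allylic strain against the alkenyl arm and places both ether oxygens outward in the s-cis diene.

Step 5
Reactants: 8 1,1-dimethoxypropan-2-one; 9 trimethyl phosphonoacetate
Product: 10 methyl (E)-4,4-dimethoxy-3-methylbut-2-enoate
Conditions: NaH, THF, 0 °C → rt; minor Z isomer removed by chromatography
Reagents that add atoms: none
Why: Horner–Wadsworth–Emmons olefination of the ketone, the ester going trans to the bulkier dimethoxymethyl group to give mainly the E enoate.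

Step 6
Reactants: 10 methyl (E)-4,4-dimethoxy-3-methylbut-2-enoate
Product: 11 methyl (E)-3-methyl-4-oxobut-2-enoate
Conditions: 1 M HCl, acetone/H2O, rt
Reagents that add atoms: water O
Why: Acid-catalysed acetal hydrolysis; the conjugated E aldehyde is the thermodynamic isomer under these conditions.

Step 7
Reactants: 7 (1Z,3E)-1-[(4-methoxybenzyl)oxy]-4-(naphthalen-2-ylmethoxy)-2-(tert-butyldimethylsilyloxy)buta-1,3-diene; 11 methyl (E)-3-methyl-4-oxobut-2-enoate
Product: 12 Diels–Alder adduct (5β-CO2Me 6β-OPMB 9β-ONAP 10β-CH3 10α-CHO cyclohexene with C7 silyl enol ether)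
Conditions: (S)-tetrahydro-1-(2-methylphenyl)-3,3-diphenyl-1H,3H-pyrrolo[1,2-c][1,3,2]oxazaborole (20 mol %) + HN(SO2CF3)2 (20 mol %), CH2Cl2, −78 °C, slow addition of 7; Et3N quench
Reagents that add atoms: none
Why: The N-protonated oxazaborolidine binds the formyl oxygen of 11 (s-trans enal, formyl C–H···O contact to the ring oxygen) and the activated enal undergoes a concerted, asynchronous [4+2] cycloaddition with s-cis 7, C5–C6 bonding running ahead of C9–C10; the closest known reaction type is the oxazaborolidinium-catalysed Diels–Alder reaction of 2-substituted enals with alkoxy- and silyloxy-dienes. The one ring formed, the carbocycle C5–C6–C7–C8–C9–C10, is closed by intermolecular suprafacial cycloaddition in which both ring bonds form in the same pericyclic event. C6 and C9 follow from the (1Z,3E) diene geometry, which holds both ether oxygens outward and therefore cis in the adduct; C5 and C10 follow from the E dienophile (CHO trans to CO2Me) and from the formyl-exo/ester-endo transition state that a 2-methyl enal normally prefers, so that CO2Me and the C10 methyl end cis to the two ether oxygens and CHO trans. The absolute configuration of all four centres is set by the (S)-catalyst, whose aryl group covers one face of the bound enal so that the diene adds to the face on which CHO → C5 → CH3 runs clockwise at C10. The step needs regioselectivity, secured by the 2-silyloxy group (C6 the most nucleophilic diene terminus) matched with formyl activation (C5 the most electrophilic carbon), and survival of the enol ether C7=C8, secured by the low temperature and the amine quench.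

Step 8
Reactants: 12 Diels–Alder adduct
Product: 13 10α-vinyl ester
Conditions: Ph3PCH3Br, KN(SiMe3)2, THF, −78 → 0 °C
Reagents that add atoms: methyltriphenylphosphonium bromide C[P+](c1ccccc1)(c1ccccc1)c1ccccc1.[Br-]
Why: Wittig methylenation of the non-enolisable neopentyl aldehyde; the ylide is too weak a base to enolise the ester, and the silyl enol ether masks the C7 ketone.

Step 9
Reactants: 13 10α-vinyl ester
Product: 15 5β-(2-hydroxypropan-2-yl) compound, via methyl ketone 14 (not isolated)
Conditions: MeLi, CeCl3 (anhydrous), THF, −78 → −20 °C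
Reagents that add atoms: methyllithium [Li]C
Why: Double addition of the weakly basic methylcerium reagent to the hindered ester gives the tertiary carbinol without enolisation at C5, which would expel the C6 ether; the enol ether again protects C7.

Step 10
Reactants: 15 5β-(2-hydroxypropan-2-yl) compound
Product: 16 5β-isopropenyl silyl enol ether
Conditions: methyl N-(triethylammoniosulfonyl)carbamate (Burgess reagent), PhMe, 60 °C
Reagents that add atoms: none
Why: Burgess dehydration by syn-elimination of the tertiary sulfamate under neutral conditions; loss of one of the six methyl hydrogens is favoured over the shielded C5–H, whose removal would create a tetrasubstituted alkene with severe allylic strain against C10 and C6.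

Step 11
Reactants: 16 5β-isopropenyl silyl enol ether
Product: 18 C7 ketone with 8α-silyloxy group, via silyloxy epoxide 17 (not isolated)
Conditions: 3-chloroperoxybenzoic acid (1.05 equiv), CH2Cl2, −20 → 0 °C
Reagents that add atoms: 3-chloroperoxybenzoic acid OOC(=O)c1cccc(Cl)c1
Why: Rubottom oxidation; the electron-rich silyl enol ether is epoxidised far faster than the vinyl and isopropenyl groups and from the α-face, opposite the pseudo-axial C6 ether and the axial C10 methyl, and acid-promoted opening with 1,4-silyl shift gives the α-silyloxy ketone with O8 α (trans to O9).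

Step 12
Reactants: 18 C7 ketone with 8α-silyloxy group
Product: 19 6β-hydroxy ketone
Conditions: (NH4)2Ce(NO3)6, MeCN/H2O 9:1, 0 °C
Reagents that add atoms: none
Why: Oxidative cleavage of the electron-rich 4-methoxybenzyl ether by the one-electron oxidant, a method known to spare 2-naphthylmethyl ethers, silyl ethers and unactivated alkenes.

Step 13
Reactants: 19 6β-hydroxy ketone
Product: 20 6β-bromoacetate
Conditions: BrCH2COBr, pyridine, CH2Cl2, −40 → 0 °C
Reagents that add atoms: bromoacetyl bromide BrCC(Br)=O
Why: O-Acylation of the secondary α-ketol hydroxyl by the reactive acid bromide under a mild base that does not enolise the ketone.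

Step 14
Reactants: 20 6β-bromoacetate
Product: 21 cis-fused 7α-hydroxy γ-lactone
Conditions: Zn dust (Me3SiCl-activated), THF, 50 °C, high dilution
Reagents that add atoms: none
Why: Intramolecular Reformatsky reaction; the zinc enolate tethered through the β-oriented O6 can reach only the β-face of the C7 carbonyl, so the γ-lactone closes cis-fused (5-exo-trig) and C7 receives its α-hydroxyl, while zinc neither reduces nor enolises the β-alkoxy ketone.

Step 15
Reactants: 21 cis-fused 7α-hydroxy γ-lactone
Product: 22 C11 dimethylaminomethyl lactone (C11 epimers)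
Conditions: LiN(iPr)2 (3 equiv), THF, −78 °C; then CH2=NMe2 I, −78 → 0 °C
Reagents that add atoms: N,N-dimethylmethyleneiminium iodide C=[N+](C)C.[I-]
Why: Mannich-type α-aminomethylation of the lactone through its alkoxide–enolate dianion, in which the β-alkoxide cannot be eliminated; the configuration at C11 is irrelevant.

Step 16
Reactants: 22 C11 dimethylaminomethyl lactone
Product: 24 α-methylene lactone (O8 silyl and O9 NAP), via trimethylammonium iodide 23 (not isolated)
Conditions: MeI, MeOH/CH2Cl2, rt; then aq. NaHCO3, EtOAc, rt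
Reagents that add atoms: none
Why: N-Quaternisation and base-induced β-elimination of trimethylamine (E1cB) give the exocyclic C11=C13 alkene; C7 bears no hydrogen, so no endocyclic isomer can form.

Step 17
Reactants: 24 α-methylene lactone (O8 silyl and O9 NAP)
Product: 25 9β-alcohol
Conditions: 2,3-dichloro-5,6-dicyano-1,4-benzoquinone (DDQ), CH2Cl2/pH 7 phosphate buffer, 0 °C → rt
Reagents that add atoms: none
Why: Oxidative removal of the 2-naphthylmethyl ether by hydride abstraction and hydrolysis of the oxocarbenium ion, conditions that leave the alkenes, the silyl ether and the lactone untouched.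

Step 18
Reactants: 25 9β-alcohol; 26 angelic acid
Product: 28 9β-angelate 8α-silyl ether, via mixed anhydride 27 (not isolated)
Conditions: 26, 2,4,6-Cl3C6H2COCl, Et3N, PhMe, rt; then 25, 75 °C
Reagents that add atoms: none
Why: Yamaguchi-type esterification through the mixed anhydride, run without a nucleophilic catalyst to keep the Z geometry; only the secondary C9 hydroxyl can react, since O8 is silylated and the tertiary C7 hydroxyl is inert.

Step 19
Reactants: 28 9β-angelate 8α-silyl ether
Product: 29 CNP0114166.3 (target)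
Conditions: HF·pyridine, pyridine/THF, 0 °C → rt
Reagents that add atoms: none
Why: Fluoride cleavage of the secondary silyl ether under mildly acidic conditions that avoid acyl migration from O9 to O8, angelate isomerisation and conjugate addition to the methylene lactone.

**Compound list**

1 | 2-chloro-N-methoxy-N-methylacetamide | ClCC(=O)N(C)OC | starting material
2 | 4-methoxybenzyl alcohol | COc1ccc(CO)cc1 | starting material
3 | N-methoxy-2-[(4-methoxybenzyl)oxy]-N-methylacetamide | COc1ccc(COCC(=O)N(C)OC)cc1 | intermediate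
4 | 1-[(4-methoxybenzyl)oxy]but-3-yn-2-one | COc1ccc(COCC(=O)C#C)cc1 | intermediate
5 | naphthalen-2-ylmethanol | OCc1ccc2ccccc2c1 | starting material
6 | (E)-1-[(4-methoxybenzyl)oxy]-4-(naphthalen-2-ylmethoxy)but-3-en-2-one | COc1ccc(COCC(=O)/C=C/OCc2ccc3ccccc3c2)cc1 | intermediate
7 | (1Z,3E)-1-[(4-methoxybenzyl)oxy]-4-(naphthalen-2-ylmethoxy)-2-(tert-butyldimethylsilyloxy)buta-1,3-diene | COc1ccc(CO/C=C(O[Si](C)(C)C(C)(C)C)/C=C/OCc2ccc3ccccc3c2)cc1 | intermediate
8 | 1,1-dimethoxypropan-2-one | CC(=O)C(OC)OC | starting material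
9 | trimethyl phosphonoacetate | COC(=O)CP(=O)(OC)OC | starting material
10 | methyl (E)-4,4-dimethoxy-3-methylbut-2-enoate | COC(OC)/C(C)=C/C(=O)OC | intermediate
11 | methyl (E)-3-methyl-4-oxobut-2-enoate | O=C/C(C)=C/C(=O)OC | intermediate
12 | methyl 6-formyl-2-[(4-methoxybenzyl)oxy]-6-methyl-5-(naphthalen-2-ylmethoxy)-3-(tert-butyldimethylsilyloxy)cyclohex-3-ene-1-carboxylate; 5β-CO2Me, 6β-OPMB, 9β-ONAP, 10β-CH3, 10α-CHO | O=C[C@@]1(C)[C@H](C(=O)OC)[C@H](OCc2ccc(OC)cc2)C(O[Si](C)(C)C(C)(C)C)=C[C@@H]1OCc3ccc4ccccc4c3 | intermediate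
13 | 10α-vinyl analogue of 12 (methyl 6-ethenyl-6-methyl cyclohexenecarboxylate, other groups unchanged) | C=C[C@@]1(C)[C@H](C(=O)OC)[C@H](OCc2ccc(OC)cc2)C(O[Si](C)(C)C(C)(C)C)=C[C@@H]1OCc3ccc4ccccc4c3 | intermediate
14 | 5β-acetyl analogue of 13 (methyl ketone) | C=C[C@@]1(C)[C@H](C(C)=O)[C@H](OCc2ccc(OC)cc2)C(O[Si](C)(C)C(C)(C)C)=C[C@@H]1OCc3ccc4ccccc4c3 | intermediate (not isolated)
15 | 5β-(2-hydroxypropan-2-yl) analogue of 13 (tertiary alcohol) | C=C[C@@]1(C)[C@H](C(C)(C)O)[C@H](OCc2ccc(OC)cc2)C(O[Si](C)(C)C(C)(C)C)=C[C@@H]1OCc3ccc4ccccc4c3 | intermediate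
16 | 5β-isopropenyl-10α-vinyl-10β-methyl-6β-OPMB-9β-ONAP cyclohexene, C7 tert-butyldimethylsilyl enol ether | C=C[C@@]1(C)[C@H](C(=C)C)[C@H](OCc2ccc(OC)cc2)C(O[Si](C)(C)C(C)(C)C)=C[C@@H]1OCc3ccc4ccccc4c3 | intermediate
17 | 7α,8α-epoxide of 16 (C7 silyloxy oxirane) | C=C[C@@]1(C)[C@H](C(=C)C)[C@H](OCc2ccc(OC)cc2)[C@@]3(O[Si](C)(C)C(C)(C)C)O[C@H]3[C@@H]1OCc4ccc5ccccc5c4 | intermediate (not isolated)
18 | cyclohexan-7-one with 8α-OSi(tBu)Me2, 6β-OPMB, 9β-ONAP, 5β-isopropenyl, 10α-vinyl, 10β-CH3 | C=C[C@@]1(C)[C@H](C(=C)C)[C@H](OCc2ccc(OC)cc2)C(=O)[C@@H](O[Si](C)(C)C(C)(C)C)[C@@H]1OCc3ccc4ccccc4c3 | intermediate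
19 | 6β-hydroxy analogue of 18 (α-ketol) | C=C[C@@]1(C)[C@H](C(=C)C)[C@H](O)C(=O)[C@@H](O[Si](C)(C)C(C)(C)C)[C@@H]1OCc2ccc3ccccc3c2 | intermediate
20 | 6β-O-bromoacetate of 19 | C=C[C@@]1(C)[C@H](C(=C)C)[C@H](OC(=O)CBr)C(=O)[C@@H](O[Si](C)(C)C(C)(C)C)[C@@H]1OCc2ccc3ccccc3c2 | intermediate
21 | cis-fused 12,6β-lactone with 7α-OH, C11H2, 8α-OSi(tBu)Me2, 9β-ONAP | C=C[C@@]1(C)[C@H](C(=C)C)[C@@H]2OC(=O)C[C@]2(O)[C@@H](O[Si](C)(C)C(C)(C)C)[C@@H]1OCc3ccc4ccccc4c3 | intermediate
22 | 11-(dimethylaminomethyl) derivative of 21 (C11 epimers) | C=C[C@@]1(C)[C@H](C(=C)C)[C@@H]2OC(=O)C(CN(C)C)[C@]2(O)[C@@H](O[Si](C)(C)C(C)(C)C)[C@@H]1OCc3ccc4ccccc4c3 | intermediate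
23 | trimethylammonium iodide of 22 | C=C[C@@]1(C)[C@H](C(=C)C)[C@@H]2OC(=O)C(C[N+](C)(C)C)[C@]2(O)[C@@H](O[Si](C)(C)C(C)(C)C)[C@@H]1OCc3ccc4ccccc4c3.[I-] | intermediate (not isolated)
24 | 11(13)-methylene lactone with 7α-OH, 8α-OSi(tBu)Me2, 9β-ONAP | C=C[C@@]1(C)[C@H](C(=C)C)[C@@H]2OC(=O)C(=C)[C@]2(O)[C@@H](O[Si](C)(C)C(C)(C)C)[C@@H]1OCc3ccc4ccccc4c3 | intermediate
25 | 9β-hydroxy analogue of 24 | C=C[C@@]1(C)[C@H](C(=C)C)[C@@H]2OC(=O)C(=C)[C@]2(O)[C@@H](O[Si](C)(C)C(C)(C)C)[C@@H]1O | intermediate
26 | angelic acid, (Z)-2-methylbut-2-enoic acid | C/C=C(/C)C(=O)O | starting material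
27 | (Z)-2-methylbut-2-enoic 2,4,6-trichlorobenzoic anhydride | C/C=C(/C)C(=O)OC(=O)c1c(Cl)cc(Cl)cc1Cl | intermediate (not isolated)
28 | 9β-angeloyloxy-8α-(tert-butyldimethylsilyloxy)-7α-hydroxy lactone | C=C[C@@]1(C)[C@H](C(=C)C)[C@@H]2OC(=O)C(=C)[C@]2(O)[C@@H](O[Si](C)(C)C(C)(C)C)[C@@H]1OC(=O)/C(C)=C\C | intermediate
29 | CNP0114166.3: 9β-angeloyloxy-7α,8α-dihydroxyelema-1,3,11(13)-trien-12,6β-olide | C=C[C@@]1(C)[C@H](C(=C)C)[C@@H]2OC(=O)C(=C)[C@]2(O)[C@@H](O)[C@@H]1OC(=O)/C(C)=C\C | target

**Step count and risks**

Total steps: 19. Longest linear sequence: 17 steps (steps 1–4 and 7–19); the dienophile arm (steps 5–6) is convergent.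

Steps most likely to fail:

1. Step 7. The cationic boron Lewis acid may divert the trioxygenated diene into stepwise Mukaiyama–Michael addition or ionise its enol ethers before cycloaddition; the formyl-endo transition state may compete with the formyl-exo one; and facial discrimination may be poor. Fallback: setting out from 7 and 11, an uncatalysed thermal cycloaddition (toluene, 80 °C, 2,6-di-tert-butyl-4-methylphenol as inhibitor, no Lewis acid) should give the racemic adduct, that is 12 together with the mirror-image adduct ent-12 F1. Resolution on a chiral stationary phase (amylose tris(3,5-dimethylphenylcarbamate), preparative HPLC) returns to the route at 12. This replaces catalyst control by racemic synthesis and resolution.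

2. Step 14. Zinc insertion may be slow, and ring closure through the less populated s-cis ester rotamer may be outrun by intermolecular aldol addition or by protonation of the enolate to the simple acetate. Fallback: setting out from 19, acetylation (Ac2O, 4-(dimethylamino)pyridine, pyridine, 0 °C) should give the 6β-acetate F2. Treatment with LiN(SiMe3)2 in THF at −78 °C should then close the ring by base-mediated intramolecular aldol lactonisation, with the same tether control of C7, and return to the route at 21.

3. Step 18. The activated angeloyl unit may isomerise from Z to E (tiglate), acylation of the neopentyl C9 hydroxyl next to the C8 silyl ether may be sluggish, and the silyl group may migrate from O8 to O9 on heating with base. Fallback: setting out from 25, esterification with 2-[bis(2,2,2-trifluoroethoxy)phosphoryl]propanoic acid (N-(3-dimethylaminopropyl)-N'-ethylcarbodiimide hydrochloride, 4-(dimethylamino)pyridine, CH2Cl2) should give the C9 phosphonopropanoate F3. A Z-selective Still–Gennari olefination with acetaldehyde (KN(SiMe3)2, 18-crown-6, THF, −78 °C) then builds the angelate double bond on the ester and returns to the route at 28.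

**Further compounds**

F1 | step 7 | ent-12, mirror image of the Diels–Alder adduct 12 | O=C[C@]1(C)[C@@H](C(=O)OC)[C@@H](OCc2ccc(OC)cc2)C(O[Si](C)(C)C(C)(C)C)=C[C@H]1OCc3ccc4ccccc4c3
F2 | step 14 | 6β-O-acetate of 19 | C=C[C@@]1(C)[C@H](C(=C)C)[C@H](OC(C)=O)C(=O)[C@@H](O[Si](C)(C)C(C)(C)C)[C@@H]1OCc2ccc3ccccc3c2
F3 | step 18 | 9β-O-{2-[bis(2,2,2-trifluoroethoxy)phosphoryl]propanoate} of 25 | C=C[C@@]1(C)[C@H](C(=C)C)[C@@H]2OC(=O)C(=C)[C@]2(O)[C@@H](O[Si](C)(C)C(C)(C)C)[C@@H]1OC(=O)C(C)P(=O)(OCC(F)(F)F)OCC(F)(F)F
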